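The route rests on cutting the furanone (O, C1, C2, C3, C4; germacrane numbering) back to a 4,5-oxirane set by Sharpless epoxidation. In the ten-membered epoxy ynone 22, base removes the acidic butenolide γ-proton at C6; the dienolate expels the oxirane oxygen from C5, and the freed C4 alkoxide adds to C1 of the C1≡C2–C3=O ynone. One operation enlarges the three-membered ring O–C4–C5 to the five-membered ring O–C4–C3–C2–C1, creates the C5=C6 enol lactone and the 1,4-oxygen bridge, and carries the C4 configuration through. The step exploits that the furanone oxygen on C4 is allylic to C5=C6, which is vinylogous to the C12 lactone carbonyl.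

Key step: step 17

Remark: germacrane numbering is used throughout (C6/C7/C11/C12 = butenolide γ/β/α/carbonyl carbons, C13 = hydroxymethyl carbon; TBS = tert-butyldimethylsilyl, TIPS = triisopropylsilyl, PMB = 4-methoxybenzyl); C6 is carried as both epimers from 7 to 22 because it becomes sp2 in step 17.

Step 1
Reactants: 1 (E)-but-2-enal; 2 ethynyltri(propan-2-yl)silane
Product: 3 (3S)-3-methyl-5-(triisopropylsilyl)pent-4-ynal
Conditions: [Rh(OAc)(C2H4)2]2 (2.5 mol%), DTBM-SEGPHOS (6 mol%, the enantiomer that gives the S product), MeOH, 40 °C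
Reagents that add atoms: none
Why: Rhodium-catalysed asymmetric conjugate alkynylation of an enal, in which the bulky bisphosphine suppresses alkyne dimerisation and the ligand enantiomer sets C10 (S).

Step 2
Reactants: 4 4-methoxybenzyl propargyl ether; 5 mucobromic acid
Product: 7 rac-3,4-dibromo-5-[(1E)-3-(4-methoxybenzyloxy)-2-methylprop-1-en-1-yl]furan-2(5H)-one, via alkenylalane 6 (not isolated)
Conditions: Me3Al (2 equiv), Cp2ZrCl2 (0.2 equiv), CH2Cl2, 0 °C to rt, excess Me3Al removed in vacuo; then sodium carboxylate of 5 (NaH, THF), −78 °C to rt; 1 M HCl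
Reagents that add atoms: trimethylaluminium, C[Al](C)C
Why: Negishi carboalumination adds methyl and aluminium syn across the alkyne (methyl to the internal carbon, hence the E-alkenylalane), which should add 1,2 to the open-chain aldehyde tautomer of the mucobromate, and acidic work-up relactonises; C6 forms as both enantiomers, which is immaterial.

Step 3
Reactants: 7 rac-dibromobutenolide; 3 (3S)-3-methyl-5-(triisopropylsilyl)pent-4-ynal
Product: 8 3-bromo-4-[(3S)-1-hydroxy-3-methyl-5-(triisopropylsilyl)pent-4-yn-1-yl]-5-[(1E)-3-(4-methoxybenzyloxy)-2-methylprop-1-en-1-yl]furan-2(5H)-one (C8 and C6 epimers)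
Conditions: CrCl2 (4 equiv), NiCl2 (5 mol%), DMF, rt
Reagents that add atoms: none
Why: Nozaki–Hiyama–Kishi coupling, in which zerovalent nickel should insert into the more electron-poor C–Br bond β to the lactone carbonyl (C7) and the derived alkenylchromium dichloride adds chemoselectively to the aldehyde; C8 forms unselectively and is corrected in steps 4 and 5.

Step 4
Reactants: 8 secondary alcohol (epimer mixture)
Product: 9 3-bromo-4-[(3S)-3-methyl-5-(triisopropylsilyl)pent-4-ynoyl]-5-[(1E)-3-(4-methoxybenzyloxy)-2-methylprop-1-en-1-yl]furan-2(5H)-one (C6 epimers)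
Conditions: Dess–Martin periodinane, CH2Cl2, rt
Reagents that add atoms: none
Why: Dess–Martin oxidation removes the uncontrolled C8 centre under non-basic conditions.

Step 5
Reactants: 9 C8 ketone
Product: 10 3-bromo-4-[(1S,3S)-1-hydroxy-3-methyl-5-(triisopropylsilyl)pent-4-yn-1-yl]-5-[(1E)-3-(4-methoxybenzyloxy)-2-methylprop-1-en-1-yl]furan-2(5H)-one (C6 epimers)
Conditions: (R)-Me-CBS [(R)-1-methyl-3,3-diphenyltetrahydro-1H,3H-pyrrolo[1,2-c][1,3,2]oxazaborole] (0.2 equiv), catecholborane (1.5 equiv), toluene, −78 °C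
Reagents that add atoms: none
Why: Corey–Bakshi–Shibata reduction, in which the fully substituted butenolide carbon is the large group so the (R)-catalyst should give (8S), while catecholborane at low temperature leaves the trisubstituted alkene untouched.

Step 6
Reactants: 10 (8S)-alcohol bearing the C11 bromide
Product: 11 3-(hydroxymethyl)-4-[(1S,3S)-1-hydroxy-3-methyl-5-(triisopropylsilyl)pent-4-yn-1-yl]-5-[(1E)-3-(4-methoxybenzyloxy)-2-methylprop-1-en-1-yl]furan-2(5H)-one (C6 epimers)
Conditions: Pd(PPh3)4 (10 mol%), (tributylstannyl)methanol (1.5 equiv), 1,4-dioxane, 90 °C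
Reagents that add atoms: (tributylstannyl)methanol, OC[Sn](CCCC)(CCCC)CCCC
Why: Stille coupling of the remaining α-bromide (C11) transfers the hydroxymethyl group (C13) under neutral conditions.

Step 7
Reactants: 11 diol
Product: 12 3-(TBSO-methyl)-4-[(1S,3S)-1-hydroxy-3-methyl-5-(triisopropylsilyl)pent-4-yn-1-yl]-5-[(1E)-3-(4-methoxybenzyloxy)-2-methylprop-1-en-1-yl]furan-2(5H)-one (C6 epimers)
Conditions: TBSCl (1.05 equiv), imidazole, CH2Cl2, −20 °C
Reagents that add atoms: tert-butyldimethylsilyl chloride, CC(C)(C)[Si](C)(C)Cl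
Why: The primary allylic alcohol should be silylated much faster than the hindered secondary C8 alcohol.

Step 8
Reactants: 13 ethyl 2-(hydroxymethyl)prop-2-enoate
Product: 14 ethyl 2-(TBSO-methyl)prop-2-enoate
Conditions: TBSCl, imidazole, CH2Cl2, 0 °C to rt
Reagents that add atoms: tert-butyldimethylsilyl chloride, CC(C)(C)[Si](C)(C)Cl
Why: Standard silylation of a primary alcohol.

Step 9
Reactants: 14 ethyl 2-(TBSO-methyl)prop-2-enoate
Product: 15 2-(TBSO-methyl)prop-2-enoic acid
Conditions: LiOH, THF/H2O, 0 °C; then 1 M HCl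
Reagents that add atoms: lithium hydroxide, [Li+].[OH-]
Why: Saponification of the ethyl ester at 0 °C, which the silyl ether should survive.

Step 10
Reactants: 12 C8 alcohol; 15 2-(TBSO-methyl)prop-2-enoic acid
Product: 16 (1S,3S)-1-{4-(TBSO-methyl)-2-[(1E)-3-(4-methoxybenzyloxy)-2-methylprop-1-en-1-yl]-5-oxo-2,5-dihydrofuran-3-yl}-3-methyl-5-(triisopropylsilyl)pent-4-yn-1-yl 2-(TBSO-methyl)prop-2-enoate (C6 epimers)
Conditions: DCC (1.5 equiv), DMAP (0.1 equiv), CH2Cl2, 0 °C to rt
Reagents that add atoms: none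
Why: Steglich esterification installs the complete C8 acyl group before the base-sensitive epoxide exists.

Step 11
Reactants: 16 PMB ether
Product: 17 allylic alcohol bearing the (1E)-3-hydroxy-2-methylprop-1-en-1-yl side chain on C6 (C6 epimers)
Conditions: DDQ (1.3 equiv), CH2Cl2/pH 7 buffer, 0 °C
Reagents that add atoms: none
Why: Oxidative cleavage of the 4-methoxybenzyl ether frees the C3 allylic alcohol without touching silyl ethers or esters.

Step 12
Reactants: 17 allylic alcohol
Product: 18 (4R,5R)-4,5-epoxy alcohol bearing a (2R,3R)-3-(hydroxymethyl)-3-methyloxiran-2-yl group on C6 (C6 epimers)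
Conditions: Ti(OiPr)4 (0.2 equiv), D-(−)-diethyl tartrate (0.25 equiv), t-BuOOH, 4 Å MS, CH2Cl2, −20 °C
Reagents that add atoms: tert-butyl hydroperoxide, CC(C)(C)OO
Why: Sharpless asymmetric epoxidation, in which D-(−)-tartrate on the E-trisubstituted primary allylic alcohol should set C4 (and C5) by reagent control whatever the C6 configuration, and the electron-poor alkenes do not react.

Step 13
Reactants: 18 epoxy alcohol bearing the silylalkyne
Product: 19 iodoalkyne epoxy alcohol (C≡C–I in place of C≡C–TIPS)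
Conditions: AgF (1.5 equiv), N-iodosuccinimide (1.2 equiv), MeCN, rt, dark
Reagents that add atoms: N-iodosuccinimide, O=C1CCC(=O)N1I
Why: Silver-mediated desilylation gives the alkynylsilver (RC≡CAg), which N-iodosuccinimide iodinates under essentially non-basic conditions.

Step 14
Reactants: 19 iodoalkyne epoxy alcohol
Product: 20 iodoalkyne α,β-epoxy aldehyde (C3 as CHO)
Conditions: PhI(OAc)2 (1.2 equiv), TEMPO (0.1 equiv), CH2Cl2, rt
Reagents that add atoms: none
Why: Oxoammonium (TEMPO) oxidation of the primary epoxy alcohol stops at the aldehyde and uses no base.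

Step 15
Reactants: 20 iodoalkyne epoxy aldehyde
Product: 21 macrocyclic propargylic alcohol (ten-membered carbocycle; C3 carbinol as both epimers)
Conditions: CrCl2 (6 equiv), NiCl2 (1 mol%), THF, rt, 0.002 M, slow addition
Reagents that add atoms: none
Why: Intramolecular Nozaki–Hiyama–Kishi alkynylation, in which divalent chromium turns the iodoalkyne into a neutral alkynylchromium dichloride that should close the ten-membered ring on the aldehyde at high dilution without touching the epoxide or the acidic C6–H.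

Step 16
Reactants: 21 macrocyclic propargylic alcohol
Product: 22 macrocyclic epoxy ynone (C1≡C2–C3=O; 4,5-epoxide; C6 epimers)
Conditions: Dess–Martin periodinane, CH2Cl2, 0 °C
Reagents that add atoms: none
Why: Dess–Martin oxidation of the propargylic alcohol gives the ynone and removes the C3 centre.

Step 17
Reactants: 22 macrocyclic epoxy ynone
Product: 25 bis-TBS ether of the target (4S,5E,8S,10S), via dienolate 23 (not isolated), via alkoxide 24 (not isolated)
Conditions: DBU (0.3 equiv), CH2Cl2, −40 °C to 0 °C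
Reagents that add atoms: none
Why: DBU removes the ring γ-proton at C6 to give the 2-oxidofuran 23, and this vinylogous enolate expels the oxirane oxygen from C5 (E1cB, as in base-induced opening of γ,δ-epoxy enoates) to give the C5=C6 enol lactone and the C4 alkoxide 24, which adds to C1 of the ynone (oxa-Michael, as in the cyclisation of α'-hydroxy ynones to 3(2H)-furanones) before protonation at C2 returns the base. The furanone closes 5-endo-dig, and the net change is enlargement of the oxirane O–C4–C5 to the ring O–C4–C3–C2–C1, which is also the transannular oxygen bridge of the ten-membered carbocycle. No new stereocentre is formed: the C4–O bond is never broken, so C4 (S) comes from step 12, while C3, C5 and C6 end up sp2. The C5=C6 geometry (C4 cis to C7) is imposed by the ten-membered ring, which already holds the linear alkyne and should not accommodate a trans double bond. Chemoselectivity needs C6–H to be removed faster than C8–H (aromatic furanolate against a simple dienolate) and the alkoxide to reach C1 before the lactone carbonyl, which the five-membered transition state secures.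

Step 18
Reactants: 25 bis-TBS ether
Product: 26 CNP0261115.1 (target)
Conditions: HF·pyridine, pyridine/THF, 0 °C to rt
Reagents that add atoms: none
Why: Buffered fluoride cleaves both primary silyl ethers under conditions that the enol lactone, the furanone and the acrylate should tolerate.

Compound list
1 | (E)-but-2-enal | C/C=C/C=O | starting material
2 | ethynyltri(propan-2-yl)silane | C#C[Si](C(C)C)(C(C)C)C(C)C | starting material
3 | (3S)-3-methyl-5-(triisopropylsilyl)pent-4-ynal | O=CC[C@H](C)C#C[Si](C(C)C)(C(C)C)C(C)C | intermediate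
4 | 1-methoxy-4-[(prop-2-yn-1-yloxy)methyl]benzene | C#CCOCc1ccc(OC)cc1 | starting material
5 | mucobromic acid (3,4-dibromo-5-hydroxyfuran-2(5H)-one) | O=C1OC(O)C(Br)=C1Br | starting material
6 | dimethyl[(1E)-3-(4-methoxybenzyloxy)-2-methylprop-1-en-1-yl]aluminium | C[Al](C)/C=C(C)/COCc1ccc(OC)cc1 | intermediate (not isolated)
7 | rac-3,4-dibromo-5-[(1E)-3-(4-methoxybenzyloxy)-2-methylprop-1-en-1-yl]furan-2(5H)-one | O=C1OC(/C=C(C)/COCc2ccc(OC)cc2)C(Br)=C1Br | intermediate
8 | 3-bromo-4-[(3S)-1-hydroxy-3-methyl-5-(triisopropylsilyl)pent-4-yn-1-yl]-5-[(1E)-3-(4-methoxybenzyloxy)-2-methylprop-1-en-1-yl]furan-2(5H)-one (C8 and C6 epimers) | OC(C[C@H](C)C#C[Si](C(C)C)(C(C)C)C(C)C)C1=C(Br)C(=O)OC1/C=C(C)/COCc1ccc(OC)cc1 | intermediate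
9 | 3-bromo-4-[(3S)-3-methyl-5-(triisopropylsilyl)pent-4-ynoyl]-5-[(1E)-3-(4-methoxybenzyloxy)-2-methylprop-1-en-1-yl]furan-2(5H)-one (C6 epimers) | O=C(C[C@H](C)C#C[Si](C(C)C)(C(C)C)C(C)C)C1=C(Br)C(=O)OC1/C=C(C)/COCc1ccc(OC)cc1 | intermediate
10 | 3-bromo-4-[(1S,3S)-1-hydroxy-3-methyl-5-(triisopropylsilyl)pent-4-yn-1-yl]-5-[(1E)-3-(4-methoxybenzyloxy)-2-methylprop-1-en-1-yl]furan-2(5H)-one (C6 epimers) | O[C@@H](C[C@H](C)C#C[Si](C(C)C)(C(C)C)C(C)C)C1=C(Br)C(=O)OC1/C=C(C)/COCc1ccc(OC)cc1 | intermediate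
11 | 3-(hydroxymethyl) analogue of 10 (C13 installed; C6 epimers) | O[C@@H](C[C@H](C)C#C[Si](C(C)C)(C(C)C)C(C)C)C1=C(CO)C(=O)OC1/C=C(C)/COCc1ccc(OC)cc1 | intermediate
12 | 3-(TBSO-methyl) analogue of 11 (C8–OH free; C6 epimers) | O[C@@H](C[C@H](C)C#C[Si](C(C)C)(C(C)C)C(C)C)C1=C(CO[Si](C)(C)C(C)(C)C)C(=O)OC1/C=C(C)/COCc1ccc(OC)cc1 | intermediate
13 | ethyl 2-(hydroxymethyl)prop-2-enoate | C=C(CO)C(=O)OCC | starting material
14 | ethyl 2-(TBSO-methyl)prop-2-enoate | C=C(CO[Si](C)(C)C(C)(C)C)C(=O)OCC | intermediate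
15 | 2-(TBSO-methyl)prop-2-enoic acid | C=C(CO[Si](C)(C)C(C)(C)C)C(=O)O | intermediate
16 | (1S,3S)-1-{4-(TBSO-methyl)-2-[(1E)-3-(4-methoxybenzyloxy)-2-methylprop-1-en-1-yl]-5-oxo-2,5-dihydrofuran-3-yl}-3-methyl-5-(triisopropylsilyl)pent-4-yn-1-yl 2-(TBSO-methyl)prop-2-enoate (C6 epimers) | C=C(CO[Si](C)(C)C(C)(C)C)C(=O)O[C@@H](C[C@H](C)C#C[Si](C(C)C)(C(C)C)C(C)C)C1=C(CO[Si](C)(C)C(C)(C)C)C(=O)OC1/C=C(C)/COCc1ccc(OC)cc1 | intermediate
17 | allylic alcohol: 16 without the PMB group (C6 epimers) | C=C(CO[Si](C)(C)C(C)(C)C)C(=O)O[C@@H](C[C@H](C)C#C[Si](C(C)C)(C(C)C)C(C)C)C1=C(CO[Si](C)(C)C(C)(C)C)C(=O)OC1/C=C(C)/CO | intermediate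
18 | (4R,5R)-4,5-epoxy alcohol of 17 (C6 epimers) | C=C(CO[Si](C)(C)C(C)(C)C)C(=O)O[C@@H](C[C@H](C)C#C[Si](C(C)C)(C(C)C)C(C)C)C1=C(CO[Si](C)(C)C(C)(C)C)C(=O)OC1[C@H]2O[C@]2(C)CO | intermediate
19 | iodoalkyne epoxy alcohol: 18 with C≡C–I | C=C(CO[Si](C)(C)C(C)(C)C)C(=O)O[C@@H](C[C@H](C)C#CI)C1=C(CO[Si](C)(C)C(C)(C)C)C(=O)OC1[C@H]2O[C@]2(C)CO | intermediate
20 | iodoalkyne epoxy aldehyde: 19 with C3 as CHO (oxirane geometry as in 18) | C=C(CO[Si](C)(C)C(C)(C)C)C(=O)O[C@@H](C[C@H](C)C#CI)C1=C(CO[Si](C)(C)C(C)(C)C)C(=O)OC1[C@H]2O[C@]2(C)C=O | intermediate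
21 | macrocyclic propargylic alcohol: ten-membered carbocycle C1–C10 with C1≡C2, C3–OH (both epimers), 4,5-oxirane with the geometry of 18, 6,12-olide (C7=C11, 13-OTBS), (8S)-[2-(TBSO-methyl)acryloyloxy], (10S)-methyl (C6 epimers) | C=C(CO[Si](C)(C)C(C)(C)C)C(=O)O[C@H]1C[C@H](C)C#CC(O)[C@@]3(C)O[C@@H]3C2OC(=O)C(CO[Si](C)(C)C(C)(C)C)=C12 | intermediate
22 | macrocyclic epoxy ynone: 21 with C3=O (C6 epimers) | C=C(CO[Si](C)(C)C(C)(C)C)C(=O)O[C@H]1C[C@H](C)C#CC(=O)[C@@]3(C)O[C@@H]3C2OC(=O)C(CO[Si](C)(C)C(C)(C)C)=C12 | intermediate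
23 | C6 dienolate (2-oxidofuran) of 22, DBU-H+ salt | C=C(CO[Si](C)(C)C(C)(C)C)C(=O)O[C@H]1C[C@H](C)C#CC(=O)[C@@]3(C)O[C@@H]3C2=C1C(CO[Si](C)(C)C(C)(C)C)=C([O-])O2.C1CCC2=[NH+]CCCN2CC1 | intermediate (not isolated)
24 | C4 alkoxide with (5E)-enol lactone and intact ynone, DBU-H+ salt | C=C(CO[Si](C)(C)C(C)(C)C)C(=O)O[C@H]1C[C@H](C)C#CC(=O)[C@@](C)([O-])/C=C2/OC(=O)C(CO[Si](C)(C)C(C)(C)C)=C21.C1CCC2=[NH+]CCCN2CC1 | intermediate (not isolated)
25 | bis-TBS ether of the target (4S,5E,8S,10S) | C=C(CO[Si](C)(C)C(C)(C)C)C(=O)O[C@H]1C[C@H](C)C2=CC(=O)[C@](C)(/C=C3/OC(=O)C(CO[Si](C)(C)C(C)(C)C)=C31)O2 | intermediate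
26 | CNP0261115.1 | C=C(CO)C(=O)O[C@H]1C[C@H](C)C2=CC(=O)[C@](C)(/C=C3/OC(=O)C(CO)=C31)O2 | target

Total steps: 18 (16 in the main line, 2 for acid 15). Longest linear sequence: 15 steps (4/5 to 26 through steps 2–7 and 10–18).

Steps most likely to fail

Step 15: ring closure to the strained ten-membered cycloalkyne may lose to intermolecular coupling, or divalent chromium may reduce the epoxy aldehyde first. The fallback sets out from 19 and avoids the cycloalkyne. Dicyclohexylborane (in excess, since the free alcohol consumes one equivalent) followed by acetic acid should turn the iodoalkyne into the (Z)-iodoalkene epoxy alcohol F1. TEMPO/PhI(OAc)2 oxidation gives the (Z)-iodoalkene epoxy aldehyde F2. NiCl2/CrCl2 at high dilution closes the ring through the vinyl iodide to the macrocyclic (Z)-allylic alcohol F3, which holds an unstrained cis double bond. Dess–Martin oxidation gives the macrocyclic (Z)-epoxy enone F4. DBU then triggers the same eliminative oxirane opening, and the C4 alkoxide closes onto the enone to the 1,2-dihydro furanone F5. Dehydrogenation with 2-iodoxybenzoic acid in DMSO at 65 °C comes back to the route at 25.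

Step 17: conjugate addition of the amidine to the ynone or the acrylate, or deprotonation at C8 with loss of its configuration, may outrun the cascade, or the alkoxide may fail to reach C1. The fallback sets out from 21 and separates the events. DBU on the propargylic alcohol (no ynone present) performs only the eliminative oxirane opening to the macrocyclic 3,4-diol F6. MnO2 oxidises the propargylic alcohol selectively to the macrocyclic α'-hydroxy ynone F7. Catalytic Ph3PAuNTf2 in CH2Cl2 then closes the furanone by 5-endo-dig cyclisation and comes back to the route at 25.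

Step 3: the alkenylchromium intermediate may eliminate the allylic lactone oxygen (ring opening), or nickel may insert into the wrong C–Br bond. The fallback sets out from 7 and needs no organochromium species. Carbonylative Stille coupling with (E)-tributyl(prop-1-en-1-yl)stannane under CO (Pd2(dba)3, AsPh3) at the C7 bromide gives the crotonoyl butenolide F8. The rhodium-catalysed asymmetric conjugate alkynylation of step 1, now with 2 on the enone, sets C10 and comes back to the route at 9; steps 1, 3 and 4 are then not needed.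

Further compounds
F1 | step 15 | (Z)-iodoalkene epoxy alcohol (19 with cis-CH=CHI) | C=C(CO[Si](C)(C)C(C)(C)C)C(=O)O[C@@H](C[C@H](C)/C=C\I)C1=C(CO[Si](C)(C)C(C)(C)C)C(=O)OC1[C@H]2O[C@]2(C)CO
F2 | step 15 | (Z)-iodoalkene epoxy aldehyde | C=C(CO[Si](C)(C)C(C)(C)C)C(=O)O[C@@H](C[C@H](C)/C=C\I)C1=C(CO[Si](C)(C)C(C)(C)C)C(=O)OC1[C@H]2O[C@]2(C)C=O
F3 | step 15 | macrocyclic (Z)-allylic alcohol (C1=C2 cis, C3–OH epimers, 4,5-epoxide) | C=C(CO[Si](C)(C)C(C)(C)C)C(=O)O[C@H]1C[C@H](C)/C=C\C(O)[C@@]3(C)O[C@@H]3C2OC(=O)C(CO[Si](C)(C)C(C)(C)C)=C12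
F4 | step 15 | macrocyclic (Z)-epoxy enone | C=C(CO[Si](C)(C)C(C)(C)C)C(=O)O[C@H]1C[C@H](C)/C=C\C(=O)[C@@]3(C)O[C@@H]3C2OC(=O)C(CO[Si](C)(C)C(C)(C)C)=C12
F5 | step 15 | 1,2-dihydro furanone (bis-TBS ether, C1 epimers) | C=C(CO[Si](C)(C)C(C)(C)C)C(=O)O[C@H]1C[C@H](C)C2CC(=O)[C@](C)(/C=C3/OC(=O)C(CO[Si](C)(C)C(C)(C)C)=C31)O2
F6 | step 17 | macrocyclic 3,4-diol with (5E)-enol lactone and C1≡C2 | C=C(CO[Si](C)(C)C(C)(C)C)C(=O)O[C@H]1C[C@H](C)C#CC(O)[C@@](C)(O)/C=C2/OC(=O)C(CO[Si](C)(C)C(C)(C)C)=C21
F7 | step 17 | macrocyclic α'-hydroxy ynone | C=C(CO[Si](C)(C)C(C)(C)C)C(=O)O[C@H]1C[C@H](C)C#CC(=O)[C@@](C)(O)/C=C2/OC(=O)C(CO[Si](C)(C)C(C)(C)C)=C21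
F8 | step 3 | 3-bromo-4-[(2E)-but-2-enoyl]-5-[(1E)-3-(4-methoxybenzyloxy)-2-methylprop-1-en-1-yl]furan-2(5H)-one | C/C=C/C(=O)C1=C(Br)C(=O)OC1/C=C(C)/COCc1ccc(OC)cc1
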